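**Retrosynthetic overview**

- The strategy rests on the 3-hydroxy-4-methoxyphenyl ring: a benzene ring with OH and OMe on neighbouring carbons and the CH2 link to imidazole C5 para to OMe and meta to OH. This ring is built, not bought: C3(OH), C4(OMe), C5 and C6 come from C2–C5 of 3-methoxyfuran, the phenol oxygen is the furan oxygen, and C1/C2 are the two alkyne carbons of an imidazol-5-yl ethynyl ketone whose carbonyl later becomes the CH2.
- Last bond: the exocyclic C–N between the imidazole 2-amino group and C4 of 1-methylparabanic acid (silyl imidate condensation), after ketone-to-methylene reduction and removal of the formamidine.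
- The ynone comes from C5–H of 2-amino-4-(4-methoxybenzyl)-1-methylimidazole: Vilsmeier formylation (which also masks NH2 as the formamidine), ethynyl Grignard addition, MnO2 oxidation.
- The imidazole ring comes from an α-(methylamino) ketone and cyanamide; the ketone comes from the Weinreb amide of N-Boc-sarcosine and 4-methoxybenzylmagnesium chloride.
- Ring order: imidazole ring first, phenol ring second (key step), the imidazolidinedione ring brought in preformed at the end.

Key step: step 8

Remark (assumption): 3-methoxyfuran, 1-methylparabanic acid and the THF solutions of 4-methoxybenzylmagnesium chloride and ethynylmagnesium bromide are taken as purchased materials.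

**Route**

Step 1
Reactants: 1 N-Boc-sarcosine; 2 N,O-dimethylhydroxylamine hydrochloride
Product: 3 tert-butyl N-{2-[methoxy(methyl)amino]-2-oxoethyl}-N-methylcarbamate
Conditions: 1,1'-carbonyldiimidazole (CDI), CH2Cl2, 0 °C to rt; then 2, rt
Reagents that add atoms: none
Why: CDI amide coupling: the acid is activated as its acyl imidazolide and the liberated imidazole frees the hydroxylamine from its hydrochloride, so the Weinreb amide should form without added base.

Step 2
Reactants: 3 Weinreb amide; 4 4-methoxybenzylmagnesium chloride
Product: 5 tert-butyl N-[3-(4-methoxyphenyl)-2-oxopropyl]-N-methylcarbamate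
Conditions: 4 (1.4 equiv, THF solution), THF, −20 to 0 °C; then aq. NH4Cl
Reagents that add atoms: none
Why: Weinreb ketone synthesis: the magnesium chelate of the tetrahedral adduct holds until work-up, so the benzylic Grignard reagent adds only once and the enolisable ketone is released only on quenching (the carbamate has no N–H to consume reagent).

Step 3
Reactants: 5 Boc-protected amino ketone
Product: 6 1-(4-methoxyphenyl)-3-(methylamino)propan-2-one hydrochloride
Conditions: 4 M HCl in 1,4-dioxane, rt
Reagents that add atoms: hydrogen chloride, Cl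
Why: Acidolytic Boc removal gives the α-amino ketone directly as its hydrochloride, the form in which it cannot self-condense to a dihydropyrazine.

Step 4
Reactants: 6 amino ketone hydrochloride
Product: 8 4-(4-methoxybenzyl)-1-methyl-1H-imidazol-2-amine, via N-methyl-N-(2-oxoalkyl)guanidine 7 (not isolated)
Conditions: H2NCN (5 equiv), H2O/EtOH, pH 4.5, 95 °C; then aq. NaOH to pH 10
Reagents that add atoms: cyanamide, NC#N
Why: Classical α-amino ketone–cyanamide synthesis of 2-aminoimidazoles: the secondary amine adds to the nitrile to give guanidine 7, whose NH2 closes onto the ketone and dehydrates, which places methyl on N1, the benzyl group on C4 and leaves C5 unsubstituted.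

Step 5
Reactants: 8 2-aminoimidazole
Product: 11 (E)-N'-[5-formyl-4-(4-methoxybenzyl)-1-methyl-1H-imidazol-2-yl]-N,N-dimethylformimidamide, via C5-unsubstituted formamidine 9 (not isolated), via C5 iminium chloride 10 (not isolated)
Conditions: POCl3 (3.5 equiv), DMF, 0 °C then 70 °C; then aq. NaOH to pH 9, 0 °C
Reagents that add atoms: N,N-dimethylformamide, CN(C)C=O
Why: Vilsmeier–Haack reaction: the chloroiminium reagent first converts the primary amine into the N,N-dimethylformamidine and then attacks C5, the only free ring carbon and an enamine-like position, as is known for 2-aminothiazoles and related 2-aminoazoles; mild basic hydrolysis of the C5 iminium salt should free the aldehyde while the amidine stays on.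

Step 6
Reactants: 11 amidine aldehyde
Product: 12 (E)-N'-[5-(1-hydroxyprop-2-yn-1-yl)-4-(4-methoxybenzyl)-1-methyl-1H-imidazol-2-yl]-N,N-dimethylformimidamide (racemic)
Conditions: HC≡CMgBr (2.5 equiv), THF, −20 to 0 °C; then aq. NH4Cl
Reagents that add atoms: ethynylmagnesium bromide, C#C[Mg]Br
Why: 1,2-Addition of an alkynyl Grignard reagent to the aldehyde, which is far more electrophilic than the formamidine; the carbinol centre is formed racemic and is removed in step 7.

Step 7
Reactants: 12 propargylic alcohol
Product: 13 (E)-N'-[4-(4-methoxybenzyl)-1-methyl-5-(prop-2-ynoyl)-1H-imidazol-2-yl]-N,N-dimethylformimidamide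
Conditions: activated MnO2 (15 equiv), CH2Cl2, rt
Reagents that add atoms: none
Why: MnO2 oxidation of a doubly activated (propargylic and heteroaryl) secondary alcohol under neutral conditions, which should leave the amidine and the benzylic CH2 untouched and introduce no base or nucleophile that could add to the terminal ynone.

Step 8
Reactants: 13 imidazol-5-yl ethynyl ketone; 14 3-methoxyfuran
Product: 16 (E)-N'-[5-(3-hydroxy-4-methoxybenzoyl)-4-(4-methoxybenzyl)-1-methyl-1H-imidazol-2-yl]-N,N-dimethylformimidamide, via 7-oxanorbornadiene cycloadduct 15 (not isolated)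
Conditions: 14 (3 equiv), toluene, rt to 60 °C, sealed tube; concentrate; then CF3CO2H (3 equiv), CH2Cl2, 0 °C; aq. NaHCO3
Reagents that add atoms: none
Why: This is a normal-demand Diels–Alder reaction between the electron-rich diene of 3-methoxyfuran and the electron-poor triple bond of the ynone: furan C2, the terminus with the largest HOMO coefficient because it adjoins the methoxy-bearing C3, bonds to the unsubstituted β-carbon of the ynone and furan C5 to the α-carbon, so the six-membered carbocycle closes by [4+2] cycloaddition as the 7-oxanorbornadiene 15. Acid then breaks the bridging C–O bond at the former furan C5, because only that heterolysis gives a cation that the enol ether stabilises as a vinylogous oxocarbenium ion (breaking the other C–O bond would leave the methoxy group cross-conjugated and put the charge in conjugation with the acyl-bearing carbon), and loss of the proton from the former furan C2 aromatises the ring with the furan oxygen kept as the free phenol. The closest known reaction type is the furan–alkyne cycloaddition followed by isomerisation of the oxanorbornadiene to a phenol. The two bridgehead stereocentres of 15 are formed racemic and both vanish on aromatisation, so no stereocontrol is needed. The step needs "para" regiochemistry (methoxy para and hydroxyl meta to the acyl carbon), which the pairing of the methoxy-directed furan C2 with the carbonyl-polarised β-carbon should secure, and it needs cycloaddition to outrun open-chain conjugate addition of the furan, which the non-polar medium free of Lewis acid favours because it does not stabilise a zwitterion; the formamidine keeps the 2-amino nitrogen from adding to the ynone.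

Step 9
Reactants: 16 aryl imidazolyl ketone
Product: 17 (E)-N'-{5-[hydroxy(3-hydroxy-4-methoxyphenyl)methyl]-4-(4-methoxybenzyl)-1-methyl-1H-imidazol-2-yl}-N,N-dimethylformimidamide (racemic)
Conditions: NaBH4 (4 equiv), MeOH/THF, 0 °C to rt
Reagents that add atoms: none
Why: Borohydride reduction of the diaryl ketone to the racemic carbinol; at or below room temperature the ketone should be reduced well before the formamidine, and the stereocentre is removed in step 10.

Step 10
Reactants: 17 diaryl carbinol
Product: 18 (E)-N'-[5-(3-hydroxy-4-methoxybenzyl)-4-(4-methoxybenzyl)-1-methyl-1H-imidazol-2-yl]-N,N-dimethylformimidamide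
Conditions: Et3SiH (5 equiv), CF3CO2H/CH2Cl2 (1:4), 0 °C to rt; aq. NaHCO3
Reagents that add atoms: none
Why: Ionic hydrogenation: CF3CO2H ionises the doubly benzylic carbinol to a cation stabilised by the 2-aminoimidazole and the aryl ring and Et3SiH delivers hydride to give the methylene, while the phenol, the aryl ethers and the protonated amidine are inert under these anhydrous conditions.

Step 11
Reactants: 18 amidine-protected diarylmethane
Product: 19 5-{[2-amino-4-(4-methoxybenzyl)-1-methyl-1H-imidazol-5-yl]methyl}-2-methoxyphenol
Conditions: N2H4·H2O (10 equiv), EtOH, 80 °C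
Reagents that add atoms: none
Why: Transamidination with hydrazine, the standard cleavage of an N,N-dimethylformamidine, should free the primary 2-amino group, since nothing else in the molecule is electrophilic.

Step 12
Reactants: 19 free 2-aminoimidazole; 20 1-methylparabanic acid (1-methylimidazolidine-2,4,5-trione)
Product: 23 naamidine B, via O-silyl imidate 21 (not isolated), via naamidine B trimethylsilyl ether 22 (not isolated)
Conditions: 20 (3 equiv), MeC(OSiMe3)=NSiMe3 (BSA), MeCN, 80 °C; then 19, toluene, 110 °C; then H2O
Reagents that add atoms: none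
Why: O-Silylation turns the N3–H lactam of 20 into imidate 21, whose C4 then undergoes addition–elimination by the 2-amino group with loss of silanol, a known condensation for attaching this dehydrohydantoin ring to 2-aminoimidazoles; the phenol is silylated in the flask to 22 and is freed again on aqueous work-up.

**Compound list**

1 | N-Boc-sarcosine | CN(CC(=O)O)C(=O)OC(C)(C)C | starting material
2 | N,O-dimethylhydroxylamine hydrochloride | CNOC.Cl | starting material
3 | tert-butyl N-{2-[methoxy(methyl)amino]-2-oxoethyl}-N-methylcarbamate | CON(C)C(=O)CN(C)C(=O)OC(C)(C)C | intermediate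
4 | 4-methoxybenzylmagnesium chloride | COc1ccc(C[Mg]Cl)cc1 | starting material
5 | tert-butyl N-[3-(4-methoxyphenyl)-2-oxopropyl]-N-methylcarbamate | COc1ccc(CC(=O)CN(C)C(=O)OC(C)(C)C)cc1 | intermediate
6 | 1-(4-methoxyphenyl)-3-(methylamino)propan-2-one hydrochloride | CNCC(=O)Cc1ccc(OC)cc1.Cl | intermediate
7 | 1-[3-(4-methoxyphenyl)-2-oxopropyl]-1-methylguanidine | CN(CC(=O)Cc1ccc(OC)cc1)C(=N)N | intermediate (not isolated)
8 | 4-(4-methoxybenzyl)-1-methyl-1H-imidazol-2-amine | Cn1cc(Cc2ccc(OC)cc2)nc1N | intermediate
9 | (E)-N'-[4-(4-methoxybenzyl)-1-methyl-1H-imidazol-2-yl]-N,N-dimethylformimidamide | CN(C)/C=N/c1nc(Cc2ccc(OC)cc2)cn1C | intermediate (not isolated)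
10 | C5 (dimethyliminio)methyl derivative of 9, chloride salt | CN(C)/C=N/c1nc(Cc2ccc(OC)cc2)c(C=[N+](C)C)n1C.[Cl-] | intermediate (not isolated)
11 | (E)-N'-[5-formyl-4-(4-methoxybenzyl)-1-methyl-1H-imidazol-2-yl]-N,N-dimethylformimidamide | CN(C)/C=N/c1nc(Cc2ccc(OC)cc2)c(C=O)n1C | intermediate
12 | (E)-N'-[5-(1-hydroxyprop-2-yn-1-yl)-4-(4-methoxybenzyl)-1-methyl-1H-imidazol-2-yl]-N,N-dimethylformimidamide, racemic | CN(C)/C=N/c1nc(Cc2ccc(OC)cc2)c(C(O)C#C)n1C | intermediate
13 | (E)-N'-[4-(4-methoxybenzyl)-1-methyl-5-(prop-2-ynoyl)-1H-imidazol-2-yl]-N,N-dimethylformimidamide | CN(C)/C=N/c1nc(Cc2ccc(OC)cc2)c(C(=O)C#C)n1C | intermediate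
14 | 3-methoxyfuran | COc1ccoc1 | starting material
15 | amidine-protected imidazol-5-yl 5-methoxy-7-oxabicyclo[2.2.1]hepta-2,5-dien-2-yl ketone, racemic (bridgehead configuration fixed by the bicycle) | COC1=CC2OC1C=C2C(=O)c1c(Cc2ccc(OC)cc2)nc(/N=C/N(C)C)n1C | intermediate (not isolated)
16 | (E)-N'-[5-(3-hydroxy-4-methoxybenzoyl)-4-(4-methoxybenzyl)-1-methyl-1H-imidazol-2-yl]-N,N-dimethylformimidamide | CN(C)/C=N/c1nc(Cc2ccc(OC)cc2)c(C(=O)c2ccc(OC)c(O)c2)n1C | intermediate
17 | (E)-N'-{5-[hydroxy(3-hydroxy-4-methoxyphenyl)methyl]-4-(4-methoxybenzyl)-1-methyl-1H-imidazol-2-yl}-N,N-dimethylformimidamide, racemic | CN(C)/C=N/c1nc(Cc2ccc(OC)cc2)c(C(O)c2ccc(OC)c(O)c2)n1C | intermediate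
18 | (E)-N'-[5-(3-hydroxy-4-methoxybenzyl)-4-(4-methoxybenzyl)-1-methyl-1H-imidazol-2-yl]-N,N-dimethylformimidamide | CN(C)/C=N/c1nc(Cc2ccc(OC)cc2)c(Cc2ccc(OC)c(O)c2)n1C | intermediate
19 | 5-{[2-amino-4-(4-methoxybenzyl)-1-methyl-1H-imidazol-5-yl]methyl}-2-methoxyphenol | Cn1c(N)nc(Cc2ccc(OC)cc2)c1Cc1ccc(OC)c(O)c1 | intermediate
20 | 1-methylparabanic acid | CN1C(=O)NC(=O)C1=O | starting material
21 | 1-methyl-4-(trimethylsilyloxy)-1H-imidazole-2,5-dione | CN1C(=O)N=C(O[Si](C)(C)C)C1=O | intermediate (not isolated)
22 | naamidine B O-trimethylsilyl ether | COc1ccc(Cc2nc(NC3=NC(=O)N(C)C3=O)n(C)c2Cc2ccc(OC)c(O[Si](C)(C)C)c2)cc1 | intermediate (not isolated)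
23 | naamidine B | COc1ccc(Cc2nc(NC3=NC(=O)N(C)C3=O)n(C)c2Cc2ccc(OC)c(O)c2)cc1 | target

**Step count**

Total steps: 12. Longest linear sequence: 12 steps, from N-Boc-sarcosine 1 to naamidine B 23.

**Steps most likely to fail, with fallbacks**

Step 8 (key cycloaddition). Three processes may defeat it: the furan may attack the ynone in open-chain fashion (electrophilic substitution at furan C2 instead of ring closure), the acid-sensitive furan may oligomerise before it cycloadds, or the oxygen bridge may open in the wrong sense. The fallback gives up building the ring and brings it in ready-made. It sets out from aldehyde 11 and comes back at 18. Purchased (5-bromo-2-methoxyphenoxy)(tert-butyl)dimethylsilane is converted with Mg in THF into [3-(tert-butyldimethylsilyloxy)-4-methoxyphenyl]magnesium bromide F1. Addition of this reagent to 11 at 0 °C should give the silyl-protected diaryl carbinol F2. Ionic hydrogenation with Et3SiH and CF3CO2H in CH2Cl2 should give the silyl-protected diarylmethane F3. Bu4NF in THF then removes the silyl ether to give 18, from which steps 11 and 12 follow unchanged.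

Step 5 (Vilsmeier formylation). The reaction may stall at the amidine stage, because protonation of the amidine and imidazole nitrogens in the acidic medium lowers the nucleophilicity of C5. The fallback sets out from 8 and comes back at 11. Me2NCH(OMe)2 in toluene at 80 °C converts 8 into the formamidine 9, now isolated. NBS in MeCN at 0 °C should brominate C5 to give the 5-bromo formamidine F4. Bromine–magnesium exchange with i-PrMgCl·LiCl in THF at 0 °C gives the imidazol-5-ylmagnesium chloride F5, which is quenched with DMF to give aldehyde 11.

Step 7 (oxidation to the terminal ynone). The ynone may be lost during oxidation and isolation by conjugate addition of the basic ring or amidine nitrogen of a second molecule, leading to oligomers on the oxidant surface or on silica. The fallback masks the alkyne terminus. It sets out from 11 and comes back at 13. Purchased lithium (trimethylsilyl)acetylide in THF at −78 °C adds to 11 to give the silylated propargylic alcohol F6. MnO2 in CH2Cl2 oxidises it to the silyl ynone F7, which is hindered at the β-carbon and can be stored. The silyl group is removed with Na2B4O7 in aqueous MeOH at rt immediately before the cycloaddition, to give 13, which is used without storage in step 8.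

**Further compounds**

F1 | step 8 | [3-(tert-butyldimethylsilyloxy)-4-methoxyphenyl]magnesium bromide | COc1ccc([Mg]Br)cc1O[Si](C)(C)C(C)(C)C
F2 | step 8 | (E)-N'-{5-[(3-(tert-butyldimethylsilyloxy)-4-methoxyphenyl)(hydroxy)methyl]-4-(4-methoxybenzyl)-1-methyl-1H-imidazol-2-yl}-N,N-dimethylformimidamide, racemic | CN(C)/C=N/c1nc(Cc2ccc(OC)cc2)c(C(O)c2ccc(OC)c(O[Si](C)(C)C(C)(C)C)c2)n1C
F3 | step 8 | (E)-N'-{5-[3-(tert-butyldimethylsilyloxy)-4-methoxybenzyl]-4-(4-methoxybenzyl)-1-methyl-1H-imidazol-2-yl}-N,N-dimethylformimidamide | CN(C)/C=N/c1nc(Cc2ccc(OC)cc2)c(Cc2ccc(OC)c(O[Si](C)(C)C(C)(C)C)c2)n1C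
F4 | step 5 | (E)-N'-[5-bromo-4-(4-methoxybenzyl)-1-methyl-1H-imidazol-2-yl]-N,N-dimethylformimidamide | CN(C)/C=N/c1nc(Cc2ccc(OC)cc2)c(Br)n1C
F5 | step 5 | {2-[(E)-(dimethylaminomethylene)amino]-4-(4-methoxybenzyl)-1-methyl-1H-imidazol-5-yl}magnesium chloride | CN(C)/C=N/c1nc(Cc2ccc(OC)cc2)c([Mg]Cl)n1C
F6 | step 7 | (E)-N'-{5-[1-hydroxy-3-(trimethylsilyl)prop-2-yn-1-yl]-4-(4-methoxybenzyl)-1-methyl-1H-imidazol-2-yl}-N,N-dimethylformimidamide, racemic | CN(C)/C=N/c1nc(Cc2ccc(OC)cc2)c(C(O)C#C[Si](C)(C)C)n1C
F7 | step 7 | (E)-N'-{4-(4-methoxybenzyl)-1-methyl-5-[3-(trimethylsilyl)prop-2-ynoyl]-1H-imidazol-2-yl}-N,N-dimethylformimidamide | CN(C)/C=N/c1nc(Cc2ccc(OC)cc2)c(C(=O)C#C[Si](C)(C)C)n1C
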